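**Retrosynthetic overview** (ring A = resorcinol ring fused to the cycloheptene and one dihydrofuran; ring B = resorcinol ring carrying the other dihydrofuran)
1. Target ⇐ hepta-O-methyl ether (global demethylation; the whole skeleton and all four stereocentres are already in place).
2. Hepta-O-methyl ether ⇐ diaryl-ketone hydrazone with an ortho O-PMB group and a silyl-enol-ether-masked aryl ketone: in one flask, Rh-carbene C–H insertion closes the ring-A dihydrobenzofuran, then acid Friedel–Crafts cyclodehydration closes the cycloheptene.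
3. Hydrazone ⇐ aryllithium of the ring-B dihydrobenzofuran + a 3-aryl-isocoumarin; lactone opening delivers the diaryl ketone and the latent C-7 ketone in one step.
4. Ring-B dihydrobenzofuran ⇐ Rh-carbene C–H insertion (opposite catalyst hand) of a hydrazone built from 4-bromo-2,6-difluorobenzonitrile by two SNAr reactions and Grignard addition.
5. Isocoumarin ⇐ o-toluate lateral acylation/lactonisation, peri-demethylation, PMB ether. Ring order: isocoumarin (sacrificial) → ring-B dihydrofuran → ring-A dihydrofuran and seven-membered ring together.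

Assumption: Rh2(R-PTAD)4 is taken to give the 3R and Rh2(S-PTAD)4 the 3S configuration at C-3 of the newly formed dihydrobenzofuran; if the sense is the reverse, the two catalysts are exchanged between steps 3 and 9.

**Step 1**
Reactants: 1 4-bromo-2,6-difluorobenzonitrile; 2 4-methoxybenzyl alcohol
Product: 4 4-bromo-2-methoxy-6-[(4-methoxybenzyl)oxy]benzonitrile, via fluoro ether 3 (not isolated)
Conditions: 2, NaH, THF, 0 °C→rt; then NaOMe, MeOH, 65 °C
Reagents that add atoms: sodium methoxide, [Na+].[O-]C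
Why: Two successive SNAr displacements of the fluorides ortho to the nitrile; the first alkoxy group deactivates the ring, so one equivalent of the PMB alkoxide stops at 3 and the second fluoride needs excess methoxide and heat, which differentiates the two ring-B oxygens; no stereocentre.

**Step 2**
Reactants: 4 4-bromo-2-methoxy-6-[(4-methoxybenzyl)oxy]benzonitrile; 5 3,5-dimethoxyphenylmagnesium bromide
Product: 7 [4-bromo-2-methoxy-6-(4-methoxybenzyloxy)phenyl](3,5-dimethoxyphenyl)methanone hydrazone, via ketimine 6 (not isolated)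
Conditions: 5 (1.5 equiv), THF/PhMe, 70 °C; MeOH; then N2H4·H2O, cat. AcOH, EtOH, 60 °C
Reagents that add atoms: hydrazine hydrate, NN.O
Why: Grignard addition to the nitrile (helped by chelation to the flanking alkoxy groups) stops at the N-magnesio ketimine, and the free N–H ketimine undergoes transimination with hydrazine much faster than a 2,6-dialkoxybenzophenone would condense; the aryl bromide is inert to ArMgBr; no stereocentre.

**Step 3**
Reactants: 7 [4-bromo-2-methoxy-6-(4-methoxybenzyloxy)phenyl](3,5-dimethoxyphenyl)methanone hydrazone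
Product: 9 (2S,3R)-6-bromo-3-(3,5-dimethoxyphenyl)-4-methoxy-2-(4-methoxyphenyl)-2,3-dihydrobenzofuran, via diazo compound 8 (not isolated)
Conditions: MnO2, CH2Cl2, 0 °C; then Rh2(R-PTAD)4 (1 mol %), −20 °C→rt
Reagents that add atoms: none
Why: Hydrazone dehydrogenation gives the diaryldiazomethane, and the Rh(II) donor/donor carbene undergoes enantioselective intramolecular 1,5 C–H insertion into the benzylic ether CH2 (a known reaction type for 2-benzyloxyphenyl aryl diazomethanes); the catalyst fixes C-3 as R, the concerted insertion gives the cis C-2, and C-2 is corrected to trans later under acid.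

**Step 4**
Reactants: 10 methyl 2,4-dimethoxy-6-methylbenzoate; 11 methyl 4-methoxybenzoate
Product: 14 6,8-dimethoxy-3-(4-methoxyphenyl)-1H-isochromen-1-one, via benzylic lithium 12 (not isolated), via keto ester 13 (not isolated)
Conditions: LDA (2.2 equiv), THF, −78 °C; 11; aq. HCl; then cat. TsOH, PhMe, 110 °C
Reagents that add atoms: none
Why: Lateral lithiation of the o-toluate, Claisen-type acylation by the anisate (second equivalent of base absorbs the acidic keto ester) and acid-catalysed enol-lactonisation give the 3-aryl-isocoumarin; no stereocentre.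

**Step 5**
Reactants: 14 6,8-dimethoxy-3-(4-methoxyphenyl)-1H-isochromen-1-one
Product: 15 8-hydroxy-6-methoxy-3-(4-methoxyphenyl)-1H-isochromen-1-one
Conditions: BCl3 (1.2 equiv), CH2Cl2, −78→0 °C; H2O
Reagents that add atoms: none
Why: Chelation-controlled BCl3 demethylation cleaves only the methoxy group peri to the lactone carbonyl; the other two aryl methyl ethers are untouched.

**Step 6**
Reactants: 15 8-hydroxy-6-methoxy-3-(4-methoxyphenyl)-1H-isochromen-1-one; 16 4-methoxybenzyl chloride
Product: 17 6-methoxy-8-[(4-methoxybenzyl)oxy]-3-(4-methoxyphenyl)-1H-isochromen-1-one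
Conditions: K2CO3, cat. Bu4NI, DMF, 60 °C
Reagents that add atoms: none
Why: Williamson etherification of the hydrogen-bonded phenol installs the benzylic ether CH2 that later becomes C-2 of the ring-A dihydrofuran.

**Step 7**
Reactants: 9 (2S,3R)-6-bromo-3-(3,5-dimethoxyphenyl)-4-methoxy-2-(4-methoxyphenyl)-2,3-dihydrobenzofuran; 17 6-methoxy-8-[(4-methoxybenzyl)oxy]-3-(4-methoxyphenyl)-1H-isochromen-1-one
Product: 20 {(2S,3R)-3-(3,5-dimethoxyphenyl)-4-methoxy-2-(4-methoxyphenyl)-2,3-dihydrobenzofuran-6-yl}{4-methoxy-2-[(4-methoxybenzyl)oxy]-6-[(Z)-2-(4-methoxyphenyl)-2-(triisopropylsilyloxy)ethenyl]phenyl}methanone, via aryllithium 18 (not isolated), via lithium enolate 19 (not isolated)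
Conditions: 9, n-BuLi, THF, −78 °C; 17, −78→−40 °C; then TIPSOTf, −78 °C→rt
Reagents that add atoms: triisopropylsilyl trifluoromethanesulfonate, CC(C)[Si](OS(=O)(=O)C(F)(F)F)(C(C)C)C(C)C
Why: Br/Li exchange, then acyl substitution at the enol-lactone carbonyl (the conjugated enolate is the leaving group) gives the hindered diaryl ketone and the Z-enolate, whose O-silylation keeps the C-7 ketone masked through the hydrazone and carbene chemistry; no new stereocentre and the existing cis centres are untouched.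

**Step 8**
Reactants: 20 the diaryl ketone of step 7
Product: 21 hydrazone of ketone 20
Conditions: N2H4·H2O (excess), EtOH, 80 °C
Reagents that add atoms: hydrazine hydrate, NN.O
Why: Condensation at the only free carbonyl (the second ketone is locked as the TIPS enol ether, which tolerates neutral hydrazine); hydrazone geometry is irrelevant.

**Step 9**
Reactants: 21 hydrazone of ketone 20
Product: 24 hepta-O-methyl ether of 25 (both dihydrofurans trans), via diazo compound 22 (not isolated), via silyl enol ether 23 (not isolated)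
Conditions: MnO2, CH2Cl2, 0 °C; Rh2(S-PTAD)4 (1 mol %), −20 °C→rt; Celite; then Bi(OTf)3 (10 mol %), ClCH2CH2Cl, 60 °C
Reagents that add atoms: none
Why: Proposed new method: MnO2 gives the diaryldiazomethane, whose Rh(II) carbene inserts into the ortho O–CH2Ar bond through a five-membered transition state (the chiral carboxylate sphere selects the carbene face and sets C-3 of the ring-A dihydrofuran as S, with C-2 cis); Bi(OTf)3 then turns the silyl enol ether into the C-7 oxocarbenium ion, which ring B captures para to its OMe and ortho to the tied-back ring oxygen (the other ortho site is shielded by the methoxy methyl) in a seven-membered Friedel–Crafts cyclodehydration to the trisubstituted alkene, while the acid equilibrates both O–CH(Ar) centres to trans by reversible C2–O ionisation and leaves both C-3 centres fixed; the closest known reaction types are the enantioselective Rh2(PTAD)4 C–H insertion of 2-benzyloxyphenyl aryl diazomethanes and the Bi(OTf)3 cyclodehydration of aryl ketones that builds the benzofuran-fused seven-membered ring of related stilbenoid dimers.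

**Step 10**
Reactants: 24 hepta-O-methyl ether of 25
Product: 25 target CNP0325907.1 (heptaphenol; ring-A dihydrofuran 2S,3S and ring-B dihydrofuran 2R,3R)
Conditions: BBr3 (excess), CH2Cl2, −78 °C→rt; MeOH/H2O
Reagents that add atoms: none
Why: Lewis-acid demethylation of all seven aryl methyl ethers; the stilbene-type alkene survives, and any residual cis-dihydrofuran converges on the thermodynamic trans isomer under these conditions, so no stereocentre changes.

**Compound list**
1 | 4-bromo-2,6-difluorobenzonitrile | N#Cc1c(F)cc(Br)cc1F | starting material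
2 | 4-methoxybenzyl alcohol | COc1ccc(CO)cc1 | starting material
3 | 4-bromo-2-fluoro-6-[(4-methoxybenzyl)oxy]benzonitrile | N#Cc1c(F)cc(Br)cc1OCc1ccc(OC)cc1 | intermediate
4 | 4-bromo-2-methoxy-6-[(4-methoxybenzyl)oxy]benzonitrile | N#Cc1c(OC)cc(Br)cc1OCc1ccc(OC)cc1 | intermediate
5 | 3,5-dimethoxyphenylmagnesium bromide | COc1cc(OC)cc([Mg]Br)c1 | starting material
6 | [4-bromo-2-methoxy-6-(4-methoxybenzyloxy)phenyl](3,5-dimethoxyphenyl)methanimine | N=C(c1cc(OC)cc(OC)c1)c1c(OC)cc(Br)cc1OCc1ccc(OC)cc1 | intermediate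
7 | [4-bromo-2-methoxy-6-(4-methoxybenzyloxy)phenyl](3,5-dimethoxyphenyl)methanone hydrazone | NN=C(c1cc(OC)cc(OC)c1)c1c(OC)cc(Br)cc1OCc1ccc(OC)cc1 | intermediate
8 | [4-bromo-2-methoxy-6-(4-methoxybenzyloxy)phenyl](3,5-dimethoxyphenyl)diazomethane | [N-]=[N+]=C(c1cc(OC)cc(OC)c1)c1c(OC)cc(Br)cc1OCc1ccc(OC)cc1 | intermediate
9 | (2S,3R)-6-bromo-3-(3,5-dimethoxyphenyl)-4-methoxy-2-(4-methoxyphenyl)-2,3-dihydrobenzofuran (cis) | Brc1cc(OC)c2c(c1)O[C@H](c1ccc(OC)cc1)[C@@H]2c1cc(OC)cc(OC)c1 | intermediate
10 | methyl 2,4-dimethoxy-6-methylbenzoate | COC(=O)c1c(C)cc(OC)cc1OC | starting material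
11 | methyl 4-methoxybenzoate | COC(=O)c1ccc(OC)cc1 | starting material
12 | methyl 2-(lithiomethyl)-4,6-dimethoxybenzoate | COC(=O)c1c(C[Li])cc(OC)cc1OC | intermediate
13 | methyl 2,4-dimethoxy-6-[2-(4-methoxyphenyl)-2-oxoethyl]benzoate | COC(=O)c1c(CC(=O)c2ccc(OC)cc2)cc(OC)cc1OC | intermediate
14 | 6,8-dimethoxy-3-(4-methoxyphenyl)-1H-isochromen-1-one | COc1ccc(C2=Cc3cc(OC)cc(OC)c3C(=O)O2)cc1 | intermediate
15 | 8-hydroxy-6-methoxy-3-(4-methoxyphenyl)-1H-isochromen-1-one | COc1ccc(C2=Cc3cc(OC)cc(O)c3C(=O)O2)cc1 | intermediate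
16 | 4-methoxybenzyl chloride | COc1ccc(CCl)cc1 | starting material
17 | 6-methoxy-8-[(4-methoxybenzyl)oxy]-3-(4-methoxyphenyl)-1H-isochromen-1-one | COc1ccc(COc2cc(OC)cc3C=C(c4ccc(OC)cc4)OC(=O)c23)cc1 | intermediate
18 | [(2S,3R)-3-(3,5-dimethoxyphenyl)-4-methoxy-2-(4-methoxyphenyl)-2,3-dihydrobenzofuran-6-yl]lithium | [Li]c1cc(OC)c2c(c1)O[C@H](c1ccc(OC)cc1)[C@@H]2c1cc(OC)cc(OC)c1 | intermediate
19 | lithium (Z)-enolate of the ring-opened diketone (diaryl ketone plus O-lithio enolate of the 4-methoxyphenyl ketone) | [Li]O/C(=C\c1cc(OC)cc(OCc2ccc(OC)cc2)c1C(=O)c1cc(OC)c2c(c1)O[C@H](c1ccc(OC)cc1)[C@@H]2c1cc(OC)cc(OC)c1)c1ccc(OC)cc1 | intermediate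
20 | {(2S,3R)-3-(3,5-dimethoxyphenyl)-4-methoxy-2-(4-methoxyphenyl)-2,3-dihydrobenzofuran-6-yl}{4-methoxy-2-[(4-methoxybenzyl)oxy]-6-[(Z)-2-(4-methoxyphenyl)-2-(triisopropylsilyloxy)ethenyl]phenyl}methanone | COc1ccc(COc2cc(OC)cc(/C=C(\O[Si](C(C)C)(C(C)C)C(C)C)c3ccc(OC)cc3)c2C(=O)c2cc(OC)c3c(c2)O[C@H](c2ccc(OC)cc2)[C@@H]3c2cc(OC)cc(OC)c2)cc1 | intermediate
21 | hydrazone of ketone 20 | COc1ccc(COc2cc(OC)cc(/C=C(\O[Si](C(C)C)(C(C)C)C(C)C)c3ccc(OC)cc3)c2C(=NN)c2cc(OC)c3c(c2)O[C@H](c2ccc(OC)cc2)[C@@H]3c2cc(OC)cc(OC)c2)cc1 | intermediate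
22 | diazo compound from 21 (C=N2 in place of C=O of 20) | COc1ccc(COc2cc(OC)cc(/C=C(\O[Si](C(C)C)(C(C)C)C(C)C)c3ccc(OC)cc3)c2C(=[N+]=[N-])c2cc(OC)c3c(c2)O[C@H](c2ccc(OC)cc2)[C@@H]3c2cc(OC)cc(OC)c2)cc1 | intermediate
23 | (2R,3S)-3-[(2S,3R)-3-(3,5-dimethoxyphenyl)-4-methoxy-2-(4-methoxyphenyl)-2,3-dihydrobenzofuran-6-yl]-6-methoxy-2-(4-methoxyphenyl)-4-[(Z)-2-(4-methoxyphenyl)-2-(triisopropylsilyloxy)ethenyl]-2,3-dihydrobenzofuran (both dihydrofurans cis) | COc1ccc(/C(O[Si](C(C)C)(C(C)C)C(C)C)=C/c2cc(OC)cc3c2[C@H](c2cc(OC)c4c(c2)O[C@H](c2ccc(OC)cc2)[C@@H]4c2cc(OC)cc(OC)c2)[C@H](c2ccc(OC)cc2)O3)cc1 | intermediate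
24 | hepta-O-methyl ether of 25 (ring-A dihydrofuran 2S,3S trans; ring-B dihydrofuran 2R,3R trans; cycloheptene closed) | COc1ccc(C2=Cc3cc(OC)cc4c3[C@H](c3cc(OC)c5c(c32)O[C@@H](c2ccc(OC)cc2)[C@@H]5c2cc(OC)cc(OC)c2)[C@@H](c2ccc(OC)cc2)O4)cc1 | intermediate
25 | CNP0325907.1 (heptaphenol; ring-A dihydrofuran 2S,3S trans; ring-B dihydrofuran 2R,3R trans) | Oc1ccc(C2=Cc3cc(O)cc4c3[C@H](c3cc(O)c5c(c32)O[C@@H](c2ccc(O)cc2)[C@@H]5c2cc(O)cc(O)c2)[C@@H](c2ccc(O)cc2)O4)cc1 | target

**Totals**
Total step count: 10. Longest linear sequence: 7 steps (steps 4–10, or steps 1–3 followed by 7–10).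

**Three steps most likely to fail**

Step 9. The carbene sits on a doubly ortho-substituted aryl ring next to an electron-rich enol ether, so enantio- and chemoselectivity of the insertion are uncertain, and the ring closure must choose between two ortho positions of ring B. The fallback sets out from 21 and comes back at 24. It gives up catalyst control for this ring: the diazo compound is decomposed with achiral Rh2(esp)2, the acid stage is run unchanged, and 24 is separated by preparative HPLC from the ring-A (2R,3R) diastereomer of the hepta-O-methyl ether F1. This is possible because the ring-B dihydrofuran is already enantiopure, so the two products are diastereomers and not enantiomers.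

Step 7. The aryllithium may add a second time to the newly formed ketone, or the enolate may not be trapped cleanly. The fallback sets out from 17 and comes back at 20. The lactone is first opened with Me(MeO)NMgCl (from MeNHOMe·HCl and i-PrMgCl) to the Weinreb keto amide F2. This is silylated (TIPSOTf, Et3N) to the Z-triisopropylsilyl enol ether Weinreb amide F3. Aryllithium 18 (from 9 and n-BuLi) then adds to F3; the chelated tetrahedral intermediate cannot over-add and gives 20 on work-up.

Step 2. The Grignard reagent may displace an ortho alkoxy group or add only sluggishly to the doubly flanked nitrile. The fallback sets out from 4 and comes back at 7. DIBAL-H reduces 4 to 4-bromo-2-methoxy-6-[(4-methoxybenzyl)oxy]benzaldehyde F4. Grignard 5 adds to it to give the diaryl carbinol F5, which is oxidised (MnO2 or Dess–Martin periodinane) to the benzophenone F6. Condensation with hydrazine hydrate (EtOH, cat. AcOH, 80 °C) gives 7.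

**Further compounds**
F1 | step 9 | ring-A (2R,3R) diastereomer of hepta-O-methyl ether 24 (ring-B dihydrofuran 2R,3R unchanged) | COc1ccc(C2=Cc3cc(OC)cc4c3[C@@H](c3cc(OC)c5c(c32)O[C@@H](c2ccc(OC)cc2)[C@@H]5c2cc(OC)cc(OC)c2)[C@H](c2ccc(OC)cc2)O4)cc1
F2 | step 7 | N-methoxy-N-methyl-4-methoxy-2-[(4-methoxybenzyl)oxy]-6-[2-(4-methoxyphenyl)-2-oxoethyl]benzamide | CON(C)C(=O)c1c(CC(=O)c2ccc(OC)cc2)cc(OC)cc1OCc1ccc(OC)cc1
F3 | step 7 | N-methoxy-N-methyl-4-methoxy-2-[(4-methoxybenzyl)oxy]-6-[(Z)-2-(4-methoxyphenyl)-2-(triisopropylsilyloxy)ethenyl]benzamide | CON(C)C(=O)c1c(/C=C(\O[Si](C(C)C)(C(C)C)C(C)C)c2ccc(OC)cc2)cc(OC)cc1OCc1ccc(OC)cc1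
F4 | step 2 | 4-bromo-2-methoxy-6-[(4-methoxybenzyl)oxy]benzaldehyde | O=Cc1c(OC)cc(Br)cc1OCc1ccc(OC)cc1
F5 | step 2 | [4-bromo-2-methoxy-6-(4-methoxybenzyloxy)phenyl](3,5-dimethoxyphenyl)methanol (racemic) | OC(c1cc(OC)cc(OC)c1)c1c(OC)cc(Br)cc1OCc1ccc(OC)cc1
F6 | step 2 | [4-bromo-2-methoxy-6-(4-methoxybenzyloxy)phenyl](3,5-dimethoxyphenyl)methanone | O=C(c1cc(OC)cc(OC)c1)c1c(OC)cc(Br)cc1OCc1ccc(OC)cc1
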